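**Assumption:** the SMILES has no stereocentre. The biaryl axis carries only OH/H and CH2CH2Ar/H as ortho groups, so it rotates freely at room temperature. I treat the target as achiral, and no step needs stereocontrol.

## Retrosynthetic overview
1. The obvious route, which I avoid, is a Suzuki union of two pre-halogenated or borylated halves followed by Wittig/hydrogenation for the arms.
2. Target ⇒ bis-acetonide 7. A final acid hydrolysis cannot touch the two anisole OMe groups.
3. 7 ⇒ dibromobiaryl 4 + 2 × alkylborane 6. Both aryl–CH2 bonds are cut at once in a two-directional B-alkyl Suzuki coupling.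
4. 4 ⇒ 3 (site-selective bromination) ⇒ key step. Ring C enters as a symmetrical 4,5-dioxygenated benzyne, attacked by C–H-lithiated catechol acetonide. Bromine transfer leaves Br exactly where the ring-C arm must go.
5. No ring is built. All four benzene rings are purchased (2 × catechol acetonide, 2 × 3-vinylanisole). The order of union is B–C first, then both A rings together.

## Route

**Step 1**
Reactants: 1, 2,2-dimethyl-1,3-benzodioxole (catechol acetonide)
Product: 2, 5,6-dibromo-2,2-dimethyl-1,3-benzodioxole
Conditions: NBS (2.1 equiv), MeCN, 0 °C → rt, dark, 16 h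
Reagents that add atoms: N-bromosuccinimide, O=C1CCC(=O)N1Br
Why: Electrophilic aromatic bromination in which each ring oxygen directs para, so Br enters C5 and then C6 (as veratrole gives 4,5-dibromoveratrole), and the neutral medium spares the ketal.

**Step 2 (key step)**
Reactants: 1, 2,2-dimethyl-1,3-benzodioxole (1.2 equiv); 2, 5,6-dibromo-2,2-dimethyl-1,3-benzodioxole (1.0 equiv)
Product: 3, 5-bromo-6-(2,2-dimethyl-1,3-benzodioxol-4-yl)-2,2-dimethyl-1,3-benzodioxole
Conditions: 1, n-BuLi (1.1 equiv), THF, 0 °C, 2 h; cool to −78 °C; add 2 in THF over 30 min; −78 °C → rt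
Reagents that add atoms: none (n-BuLi only removes H; all atoms come from 1 and 2; one Br leaves as LiBr)
Why: Directed ortho-metalation gives the 4-lithio species, which feeds an aryne-coupling chain (the manifold used to make 2-bromo-2',6'-dimethoxybiphenyl): Br/Li exchange on 2 and LiBr loss give the C2v-symmetric 5,6-aryne (no regiochemical issue), the O-stabilised ArLi carbolithiates it to form the biaryl bond, and the unstabilised 2-lithiobiaryl abstracts Br from fresh 2, which releases 3 and regenerates the aryne precursor.

**Step 3**
Reactants: 3, the monobromobiaryl from Step 2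
Product: 4, 6-bromo-4-(6-bromo-2,2-dimethyl-1,3-benzodioxol-5-yl)-2,2-dimethyl-1,3-benzodioxole
Conditions: NBS (1.02 equiv), MeCN, −20 → 0 °C, dark
Reagents that add atoms: N-bromosuccinimide, O=C1CCC(=O)N1Br
Why: Electrophilic aromatic bromination in which ring C is blocked (both para-to-O sites are occupied and Br deactivates it), so only ring B reacts, and of its two para-to-O sites the open C6 is preferred over C5, which is shielded by the twisted o-bromoaryl group.

**Step 4**
Reactants: 5, 3-vinylanisole (1-ethenyl-3-methoxybenzene)
Product: 6, 9-[2-(3-methoxyphenyl)ethyl]-9-borabicyclo[3.3.1]nonane (used as its THF solution)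
Conditions: 9-BBN (0.5 M in THF, 1.05 equiv), 0 °C → rt, 4 h
Reagents that add atoms: 9-BBN-H, [H]B1C2CCCC1CCC2
Why: Anti-Markovnikov hydroboration, in which 9-BBN places boron on the terminal carbon of styrenes with greater than 97:3 selectivity.

**Step 5**
Reactants: 4, the dibromobiaryl (1.0 equiv); 6, the B-alkyl-9-BBN (2.6 equiv)
Product: 7, 6-[2-(3-methoxyphenyl)ethyl]-4-{6-[2-(3-methoxyphenyl)ethyl]-2,2-dimethyl-1,3-benzodioxol-5-yl}-2,2-dimethyl-1,3-benzodioxole
Conditions: Pd(OAc)2 (5 mol %), SPhos (10 mol %), 3 M aq K3PO4 (6 equiv), THF, 65 °C, 16 h
Reagents that add atoms: none beyond 6 (the 9-BBN unit is lost)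
Why: Two-fold B-alkyl Suzuki–Miyaura coupling installs both saturated arms directly with no hydrogenation, since the bulky electron-rich ligand handles the electron-rich, ortho-aryl bromide and outruns β-hydride elimination, and the ketals and aryl methyl ethers are inert to aqueous phosphate.

**Step 6**
Reactants: 7, the bis-acetonide
Product: 8, isoplagilin (target)
Conditions: TFA/H2O 9:1, 0 °C → rt, 2 h, under Ar; degassed work-up
Reagents that add atoms: none (water supplies only H to the product; its O leaves in acetone)
Why: Acid-catalysed ketal hydrolysis through tertiary oxocarbenium ions (the same cleavage that releases acetonide-protected DOPA in TFA), a pathway the two aryl methyl ethers cannot follow, so they survive.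

## Compound list
1 | 2,2-dimethyl-1,3-benzodioxole (C9H10O2) | CC1(C)Oc2ccccc2O1 | starting material
2 | 5,6-dibromo-2,2-dimethyl-1,3-benzodioxole (C9H8Br2O2) | CC1(C)Oc2cc(Br)c(Br)cc2O1 | intermediate
3 | 5-bromo-6-(2,2-dimethyl-1,3-benzodioxol-4-yl)-2,2-dimethyl-1,3-benzodioxole (C18H17BrO4) | CC1(C)Oc2cccc(-c3cc4OC(C)(C)Oc4cc3Br)c2O1 | intermediate
4 | 6-bromo-4-(6-bromo-2,2-dimethyl-1,3-benzodioxol-5-yl)-2,2-dimethyl-1,3-benzodioxole (C18H16Br2O4) | CC1(C)Oc2cc(Br)cc(-c3cc4OC(C)(C)Oc4cc3Br)c2O1 | intermediate
5 | 3-vinylanisole (C9H10O) | C=Cc1cccc(OC)c1 | starting material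
6 | 9-[2-(3-methoxyphenyl)ethyl]-9-BBN (C17H25BO) | COc1cccc(CCB2C3CCCC2CCC3)c1 | intermediate
7 | isoplagilin bis-acetonide (C36H38O6) | CC1(C)Oc2cc(CCc3cccc(OC)c3)cc(-c3cc4OC(C)(C)Oc4cc3CCc3cccc(OC)c3)c2O1 | intermediate
8 | isoplagilin (C30H30O6, achiral) | COc1cccc(CCc2cc(O)c(O)c(-c3cc(O)c(O)cc3CCc3cccc(OC)c3)c2)c1 | target

## Summary
Total steps: 6.
Longest linear sequence: 5 (Steps 1 → 2 → 3 → 5 → 6).

**Steps most likely to fail, with fallbacks**
1. **Step 2, aryne chain.** The risks are sacrificial Br/Li exchange, aryne oligomerisation and competing deprotonation of 2. Fallback: abandon the aryne. Transmetalate the same 4-lithio species with ZnCl2 and run a Pd-catalysed mono-Negishi coupling on excess 2. The second bromide becomes hindered after the first coupling, so 3 is still the product.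
2. **Step 3, C6 versus C5 bromination of ring B.** The desired isomer shows two meta-coupled ring-B protons (J about 2 Hz); the wrong one shows an 8 Hz pair. Fallback: remove the late bromination by installing the ring-B arm first.
   - Convert 4-bromocatechol to its bis-MOM ether, then couple it with 6 to give the bibenzyl.
   - Lithiate next to the unhindered OMOM group, which out-directs the anisole OMe, and use that aryllithium in the aryne coupling with 2.
   - Add the second arm by a single Suzuki coupling. The same acid step removes the MOM groups and the ketal.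
3. **Step 5, double sp3–sp2 coupling at the hindered bromide.** The risks are β-hydride elimination and protodebromination. Fallback: switch to sp2–sp coupling. Run a double Sonogashira reaction of 4 with 3-ethynylanisole, then H2 over Pd/C to saturate both alkynes (the ketals are stable to this), and continue with Step 6.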